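**Strategy.** Oxolane atoms are labelled O1, C2 (aryl), C3 (bearing C9H2OAc), C4 (tertiary carbinol bearing the C7' benzyl) and C5. The route disconnects the hindered C3–C4 bond next to the fully substituted carbinol carbon. A samarium(II) ketyl–olefin cyclisation of an acyclic α-alkoxy benzyl ketone, tethered through O1 to an (E)-vinylsilane, closes the ring, forms C3–C4 and sets C3 and C4 in one event. Both centres are relayed from the single C2 stereocentre, which a catalytic asymmetric alkynylation installs. The precursor is a keto ether that unites the two C6–C3 halves of the lignan; the silyl group is the latent C9 hydroxyl.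

Key step: step 7

Assumption: benzyl(chloro)dimethylsilane, ethynylmagnesium bromide, 4-(benzyloxy)-3-methoxybenzaldehyde, 2-bromo-N-methoxy-N-methylacetamide and [4-(benzyloxy)-3-methoxyphenyl]methanol are taken as commercial; both phenols are carried as benzyl ethers to the last step.

Step 1
Reactants: 1 benzyl(chloro)dimethylsilane; 2 ethynylmagnesium bromide
Product: 3 benzyl(ethynyl)dimethylsilane
Conditions: 2 (1.3 equiv), THF, 0 °C → rt; NH4Cl aq.
Reagents that add atoms: none
Why: Nucleophilic substitution at silicon by an alkynyl Grignard reagent (silylation of an acetylide) should give the terminal silylalkyne; no stereocentre is formed.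

Step 2
Reactants: 4 4-(benzyloxy)-3-methoxybenzaldehyde; 3 benzyl(ethynyl)dimethylsilane
Product: 6 (1R)-1-[4-(benzyloxy)-3-methoxyphenyl]-3-[benzyl(dimethyl)silyl]prop-2-yn-1-ol, via alkynyl(ethyl)zinc 5 (not isolated)
Conditions: 3 (2 equiv), Et2Zn (2 equiv), toluene, reflux, 1 h; then (S)-BINOL (20 mol%), Ti(OiPr)4 (50 mol%), Et2O, rt; then 4, rt; NH4Cl aq.
Reagents that add atoms: none
Why: BINOL–titanium-catalysed enantioselective alkynylzinc addition to an aryl aldehyde is expected to deliver the alkynyl group to the Si face of 4 and so set C2 (R here only because silylalkynyl outranks aryl), the ligand antipode being used if the sense proves opposite.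

Step 3
Reactants: 6 (1R)-1-[4-(benzyloxy)-3-methoxyphenyl]-3-[benzyl(dimethyl)silyl]prop-2-yn-1-ol
Product: 7 (1S,2E)-1-[4-(benzyloxy)-3-methoxyphenyl]-3-[benzyl(dimethyl)silyl]prop-2-en-1-ol
Conditions: Red-Al (2 equiv), Et2O/THF, 0 °C → rt; Rochelle salt aq.
Reagents that add atoms: none
Why: Hydroxyl-directed trans-hydroalumination of the propargylic alcohol followed by protonolysis on work-up should give the (E)-vinylsilane without touching C2 (the descriptor becomes S only because alkenyl ranks below aryl).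

Step 4
Reactants: 7 (1S,2E)-1-[4-(benzyloxy)-3-methoxyphenyl]-3-[benzyl(dimethyl)silyl]prop-2-en-1-ol; 8 2-bromo-N-methoxy-N-methylacetamide
Product: 9 2-{[(1S,2E)-1-[4-(benzyloxy)-3-methoxyphenyl]-3-[benzyl(dimethyl)silyl]prop-2-en-1-yl]oxy}-N-methoxy-N-methylacetamide
Conditions: NaH (1.2 equiv), THF, 0 °C; then 8, Bu4NI (cat.), 0 °C → rt
Reagents that add atoms: none
Why: Williamson ether synthesis with a reactive α-bromo amide should install O1–C5 at the alkoxide oxygen, so the C2 configuration is retained.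

Step 5
Reactants: 10 [4-(benzyloxy)-3-methoxyphenyl]methanol
Product: 11 1-(benzyloxy)-4-(chloromethyl)-2-methoxybenzene
Conditions: SOCl2 (1.2 equiv), pyridine (cat.), CH2Cl2, 0 °C
Reagents that add atoms: thionyl chloride, O=S(Cl)Cl
Why: Deoxychlorination of an electron-rich benzylic alcohol with thionyl chloride is routine; no stereocentre is involved.

Step 6
Reactants: 9 2-{[(1S,2E)-1-[4-(benzyloxy)-3-methoxyphenyl]-3-[benzyl(dimethyl)silyl]prop-2-en-1-yl]oxy}-N-methoxy-N-methylacetamide; 11 1-(benzyloxy)-4-(chloromethyl)-2-methoxybenzene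
Product: 13 1-[4-(benzyloxy)-3-methoxyphenyl]-3-{[(1S,2E)-1-[4-(benzyloxy)-3-methoxyphenyl]-3-[benzyl(dimethyl)silyl]prop-2-en-1-yl]oxy}propan-2-one, via benzylic Grignard reagent 12 (not isolated)
Conditions: 11 added slowly to Mg turnings (3 equiv, I2-activated), THF, 0 °C; then 9, THF, −20 → 0 °C; NH4Cl aq.
Reagents that add atoms: none
Why: Weinreb ketone synthesis, in which the magnesium-chelated tetrahedral intermediate collapses only on work-up, should give the benzyl ketone (C7'–C4 bond) without over-addition; the vinylsilane and C2 are inert.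

Step 7
Reactants: 13 1-[4-(benzyloxy)-3-methoxyphenyl]-3-{[(1S,2E)-1-[4-(benzyloxy)-3-methoxyphenyl]-3-[benzyl(dimethyl)silyl]prop-2-en-1-yl]oxy}propan-2-one
Product: 14 (3S,4R,5S)-5-[4-(benzyloxy)-3-methoxyphenyl]-3-{[4-(benzyloxy)-3-methoxyphenyl]methyl}-4-{[benzyl(dimethyl)silyl]methyl}oxolan-3-ol
Conditions: SmI2 (3 equiv, 0.1 M in THF) premixed with HMPA (12 equiv), added over 2 h to 13 and t-BuOH (3 equiv) in THF (0.01 M), −20 °C → rt; NaHCO3 aq.
Reagents that add atoms: none
Why: Samarium(II) iodide–HMPA transfers one electron to the ketone to give a samarium(III) ketyl at C4, which adds to the β-carbon (C3) of the (E)-vinylsilane; the resulting α-silyl radical at C9 is reduced by a second equivalent and the organosamarium is protonated by tert-butanol. The closest known reaction type is the reductive ketyl–olefin cyclisation of δ,ε-unsaturated ketones, established for unactivated alkenes with HMPA, and a vinylsilane should be at least as good an acceptor. The oxolane closes in the 5-exo-trig mode through a chair-like transition state. C3 is controlled by the existing C2 centre, whose aryl group sits pseudo-equatorial next to the attacked alkene carbon and so ends trans to the new C9 arm; C4 is controlled by the bulky, electron-rich O–Sm(III)(HMPA)n group, which turns away from the alkene so that the hydroxyl ends trans to C9 and the benzyl group cis to it. The step needs cyclisation to outrun a second electron transfer that would expel the α-alkoxy group (C5–O1 cleavage) or simply reduce the ketone; the fast oxa-5-exo closure onto a radical-stabilising vinylsilane, slow addition of the reductant and high dilution should secure this. 6-endo closure is disfavoured because it would attack the silicon-bearing carbon and lose the α-silyl stabilisation.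

Step 8
Reactants: 14 (3S,4R,5S)-5-[4-(benzyloxy)-3-methoxyphenyl]-3-{[4-(benzyloxy)-3-methoxyphenyl]methyl}-4-{[benzyl(dimethyl)silyl]methyl}oxolan-3-ol
Product: 16 (3S,4R,5S)-5-[4-(benzyloxy)-3-methoxyphenyl]-3-{[4-(benzyloxy)-3-methoxyphenyl]methyl}-4-(hydroxymethyl)oxolan-3-ol, via fluorosilane 15 (not isolated)
Conditions: TBAF (2.5 equiv), THF, 0 °C → rt; then KHCO3, 30% H2O2, MeOH, rt → 40 °C
Reagents that add atoms: hydrogen peroxide, OO
Why: Tamao–Fleming oxidation, in which fluoride first cleaves the benzyl–silicon bond and peroxide then induces 1,2-migration of C9 from silicon to oxygen, should unveil the C9 alcohol under conditions that spare the electron-rich arenes and the benzylic ether; no stereocentre is touched.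

Step 9
Reactants: 16 (3S,4R,5S)-5-[4-(benzyloxy)-3-methoxyphenyl]-3-{[4-(benzyloxy)-3-methoxyphenyl]methyl}-4-(hydroxymethyl)oxolan-3-ol
Product: 17 [(2S,3R,4S)-2-[4-(benzyloxy)-3-methoxyphenyl]-4-{[4-(benzyloxy)-3-methoxyphenyl]methyl}-4-hydroxyoxolan-3-yl]methyl acetate
Conditions: Ac2O (1.2 equiv), pyridine, CH2Cl2, 0 °C
Reagents that add atoms: acetic anhydride, CC(=O)OC(C)=O
Why: O-Acetylation without an acyl-transfer catalyst should take the primary C9 hydroxyl only, since the tertiary C4 carbinol is unreactive and both phenols are masked.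

Step 10
Reactants: 17 [(2S,3R,4S)-2-[4-(benzyloxy)-3-methoxyphenyl]-4-{[4-(benzyloxy)-3-methoxyphenyl]methyl}-4-hydroxyoxolan-3-yl]methyl acetate
Product: 18 olivil monoacetate, [(2S,3R,4S)-4-hydroxy-2-(4-hydroxy-3-methoxyphenyl)-4-[(4-hydroxy-3-methoxyphenyl)methyl]oxolan-3-yl]methyl acetate
Conditions: H2 (1 atm), 10% Pd/C, EtOAc, rt, stopped at full debenzylation
Reagents that add atoms: none
Why: Catalytic hydrogenolysis of benzyl aryl ethers is much faster than cleavage of the cyclic benzylic C2–O1 ether under neutral conditions and should release both phenols, leaving the acetate and all three stereocentres untouched.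

**Compound list**

1 | benzyl(chloro)dimethylsilane | C[Si](C)(Cl)Cc1ccccc1 | starting material
2 | ethynylmagnesium bromide | C#C[Mg]Br | starting material
3 | benzyl(ethynyl)dimethylsilane | C#C[Si](C)(C)Cc1ccccc1 | intermediate
4 | 4-(benzyloxy)-3-methoxybenzaldehyde | COc1cc(C=O)ccc1OCc1ccccc1 | starting material
5 | ethyl{[benzyl(dimethyl)silyl]ethynyl}zinc | CC[Zn]C#C[Si](C)(C)Cc1ccccc1 | intermediate
6 | (1R)-1-[4-(benzyloxy)-3-methoxyphenyl]-3-[benzyl(dimethyl)silyl]prop-2-yn-1-ol | O[C@H](c1ccc(OCc2ccccc2)c(OC)c1)C#C[Si](C)(C)Cc1ccccc1 | intermediate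
7 | (1S,2E)-1-[4-(benzyloxy)-3-methoxyphenyl]-3-[benzyl(dimethyl)silyl]prop-2-en-1-ol | O[C@H](c1ccc(OCc2ccccc2)c(OC)c1)/C=C/[Si](C)(C)Cc1ccccc1 | intermediate
8 | 2-bromo-N-methoxy-N-methylacetamide | CON(C)C(=O)CBr | starting material
9 | 2-{[(1S,2E)-1-[4-(benzyloxy)-3-methoxyphenyl]-3-[benzyl(dimethyl)silyl]prop-2-en-1-yl]oxy}-N-methoxy-N-methylacetamide | CON(C)C(=O)CO[C@H](c1ccc(OCc2ccccc2)c(OC)c1)/C=C/[Si](C)(C)Cc1ccccc1 | intermediate
10 | [4-(benzyloxy)-3-methoxyphenyl]methanol | COc1cc(CO)ccc1OCc1ccccc1 | starting material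
11 | 1-(benzyloxy)-4-(chloromethyl)-2-methoxybenzene | COc1cc(CCl)ccc1OCc1ccccc1 | intermediate
12 | {[4-(benzyloxy)-3-methoxyphenyl]methyl}magnesium chloride | COc1cc(C[Mg]Cl)ccc1OCc1ccccc1 | intermediate
13 | 1-[4-(benzyloxy)-3-methoxyphenyl]-3-{[(1S,2E)-1-[4-(benzyloxy)-3-methoxyphenyl]-3-[benzyl(dimethyl)silyl]prop-2-en-1-yl]oxy}propan-2-one | COc1cc(CC(=O)CO[C@H](c2ccc(OCc3ccccc3)c(OC)c2)/C=C/[Si](C)(C)Cc2ccccc2)ccc1OCc1ccccc1 | intermediate
14 | (3S,4R,5S)-5-[4-(benzyloxy)-3-methoxyphenyl]-3-{[4-(benzyloxy)-3-methoxyphenyl]methyl}-4-{[benzyl(dimethyl)silyl]methyl}oxolan-3-ol (aryl trans to the silylmethyl arm, hydroxyl trans to it, benzyl cis to it) | COc1cc(C[C@@]2(O)CO[C@H](c3ccc(OCc4ccccc4)c(OC)c3)[C@H]2C[Si](C)(C)Cc2ccccc2)ccc1OCc1ccccc1 | intermediate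
15 | (3S,4R,5S)-5-[4-(benzyloxy)-3-methoxyphenyl]-3-{[4-(benzyloxy)-3-methoxyphenyl]methyl}-4-{[fluoro(dimethyl)silyl]methyl}oxolan-3-ol | COc1cc(C[C@@]2(O)CO[C@H](c3ccc(OCc4ccccc4)c(OC)c3)[C@H]2C[Si](C)(C)F)ccc1OCc1ccccc1 | intermediate
16 | (3S,4R,5S)-5-[4-(benzyloxy)-3-methoxyphenyl]-3-{[4-(benzyloxy)-3-methoxyphenyl]methyl}-4-(hydroxymethyl)oxolan-3-ol (di-O-benzyl olivil) | COc1cc(C[C@@]2(O)CO[C@H](c3ccc(OCc4ccccc4)c(OC)c3)[C@H]2CO)ccc1OCc1ccccc1 | intermediate
17 | [(2S,3R,4S)-2-[4-(benzyloxy)-3-methoxyphenyl]-4-{[4-(benzyloxy)-3-methoxyphenyl]methyl}-4-hydroxyoxolan-3-yl]methyl acetate | COc1cc(C[C@@]2(O)CO[C@H](c3ccc(OCc4ccccc4)c(OC)c3)[C@H]2COC(C)=O)ccc1OCc1ccccc1 | intermediate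
18 | olivil monoacetate, [(2S,3R,4S)-4-hydroxy-2-(4-hydroxy-3-methoxyphenyl)-4-[(4-hydroxy-3-methoxyphenyl)methyl]oxolan-3-yl]methyl acetate | COc1cc(C[C@@]2(O)CO[C@H](c3ccc(O)c(OC)c3)[C@H]2COC(C)=O)ccc1O | target

**Count.** Total steps: 10. Longest linear sequence: 9 (steps 1–4 and 6–10; step 5 is a side branch).

**Steps most likely to fail**

Step 7 (key step). The ketyl may take up a second electron before it cyclises, which would expel the α-alkoxy group or simply reduce the ketone, and face selectivity at C4 may erode. The fallback makes C3–C4 by a tin-hydride vinyl-radical cyclisation and oxygenates C4 afterwards. It sets out from 7: O-alkylation with 2,3-dibromopropene (NaH, THF, 0 °C) gives the 2-bromoallyl ether F1. Bu3SnH/AIBN (benzene, 80 °C) should close it 5-exo onto the vinylsilane to the 2,3-trans 4-methylene oxolane F2, with C3 again relayed from C2. Epoxidation with mCPBA/NaHCO3 (CH2Cl2, 0 °C) from the face anti to the C3 silylmethyl arm should give the spiro-epoxide F3. Copper-catalysed opening at the epoxide CH2 by the aryl Grignard reagent F4 (from commercial 1-(benzyloxy)-4-bromo-2-methoxybenzene and Mg; CuI 10 mol%, THF, −30 °C) then forms the C7'–aryl bond and the C4 carbinol, and the fallback comes back to the route at 14.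

Step 2. Enantioselectivity or conversion may be poor with this electron-rich aldehyde and a silylalkyne. The fallback sets the stereocentre by kinetic resolution and sets out from 3 and 4. The lithium acetylide F5 (3, n-BuLi, THF, −78 °C) adds to 4 to give the racemic propargylic alcohol F6, and Red-Al as in step 3 gives the racemic (E)-allylic alcohol F7. Sharpless kinetic resolution (Ti(OiPr)4, L-(+)-diisopropyl tartrate, t-BuOOH 0.6 equiv, 4 Å sieves, CH2Cl2, −20 °C) should consume the (R)-enantiomer as the erythro epoxy alcohol F8 and leave the (S)-alcohol, so the fallback comes back at 7.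

Step 6. Wurtz homocoupling during formation of the electron-rich benzylic Grignard reagent, or enolisation, may starve the acylation. The fallback replaces the Grignard reagent by a sulfone-stabilised carbanion and sets out from 11 and 9. Sodium benzenesulfinate (DMF, 60 °C) converts 11 into the benzylic sulfone F9. Deprotonation (n-BuLi, THF, −78 °C) gives the lithiated sulfone F10, which is acylated by Weinreb amide 9 to the β-keto sulfone F11 (epimers at the sulfonyl carbon). Reductive desulfonylation with aluminium amalgam (THF–H2O, 0 °C) should then give the ketone, and the fallback comes back at 13.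

**Further compounds**

F1 | step 7 | 1-(benzyloxy)-4-[(1S,2E)-3-[benzyl(dimethyl)silyl]-1-[(2-bromoprop-2-en-1-yl)oxy]prop-2-en-1-yl]-2-methoxybenzene | C=C(Br)CO[C@H](c1ccc(OCc2ccccc2)c(OC)c1)/C=C/[Si](C)(C)Cc1ccccc1
F2 | step 7 | benzyl{[(2S,3S)-2-[4-(benzyloxy)-3-methoxyphenyl]-4-methylideneoxolan-3-yl]methyl}dimethylsilane (2,3-trans) | C=C1CO[C@H](c2ccc(OCc3ccccc3)c(OC)c2)[C@H]1C[Si](C)(C)Cc1ccccc1
F3 | step 7 | spiro-epoxide of F2, 6-[4-(benzyloxy)-3-methoxyphenyl]-7-{[benzyl(dimethyl)silyl]methyl}-1,5-dioxaspiro[2.4]heptane with the epoxide oxygen trans to the silylmethyl arm | C1O[C@@]12CO[C@H](c3ccc(OCc4ccccc4)c(OC)c3)[C@H]2C[Si](C)(C)Cc1ccccc1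
F4 | step 7 | [4-(benzyloxy)-3-methoxyphenyl]magnesium bromide | COc1cc([Mg]Br)ccc1OCc1ccccc1
F5 | step 2 | lithium [benzyl(dimethyl)silyl]acetylide | [Li]C#C[Si](C)(C)Cc1ccccc1
F6 | step 2 | racemic 1-[4-(benzyloxy)-3-methoxyphenyl]-3-[benzyl(dimethyl)silyl]prop-2-yn-1-ol | OC(c1ccc(OCc2ccccc2)c(OC)c1)C#C[Si](C)(C)Cc1ccccc1
F7 | step 2 | racemic (2E)-1-[4-(benzyloxy)-3-methoxyphenyl]-3-[benzyl(dimethyl)silyl]prop-2-en-1-ol | OC(c1ccc(OCc2ccccc2)c(OC)c1)/C=C/[Si](C)(C)Cc1ccccc1
F8 | step 2 | (S)-[4-(benzyloxy)-3-methoxyphenyl]{(2S,3S)-3-[benzyl(dimethyl)silyl]oxiran-2-yl}methanol (erythro) | O[C@@H](c1ccc(OCc2ccccc2)c(OC)c1)[C@@H]1O[C@H]1[Si](C)(C)Cc1ccccc1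
F9 | step 6 | 1-(benzyloxy)-2-methoxy-4-[(phenylsulfonyl)methyl]benzene | COc1cc(CS(=O)(=O)c2ccccc2)ccc1OCc1ccccc1
F10 | step 6 | {[4-(benzyloxy)-3-methoxyphenyl](phenylsulfonyl)methyl}lithium | COc1cc(C([Li])S(=O)(=O)c2ccccc2)ccc1OCc1ccccc1
F11 | step 6 | 1-[4-(benzyloxy)-3-methoxyphenyl]-3-{[(1S,2E)-1-[4-(benzyloxy)-3-methoxyphenyl]-3-[benzyl(dimethyl)silyl]prop-2-en-1-yl]oxy}-1-(phenylsulfonyl)propan-2-one | COc1cc(C(C(=O)CO[C@H](c2ccc(OCc3ccccc3)c(OC)c2)/C=C/[Si](C)(C)Cc2ccccc2)S(=O)(=O)c2ccccc2)ccc1OCc1ccccc1
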